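**Plan**

1. Numbering (germacrane): C1 ketone, C2=C3 and the C3–O–C10 bridge form the 3(2H)-furanone, then C4=C5, C6 (lactone O), C7, C8 (ester O), C9, C10, with C11=C13 and C12 in the lactone. The retrosynthesis cuts C4=C5 first, then the O8–acyl bond, then C7–C8; inside the fragments it cuts O–C3 and C1–C2 of the furanone and C11–C12 of the butenolide.
2. Enabling feature: C4=C5 is a Z trisubstituted alkene inside the ten-membered carbocycle C1–C10, with C4 on furanone carbon C3 and C5 on lactone carbinol C6. Opening it leaves an isopropenyl group on the furanone ring and a vinyl group on the γ-lactone ring.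
3. Forward order: the furanone ring is made from (R)-citramalic acid and 2-methylbut-1-en-3-yne; a vinyl butenolide is made from acrolein; the Barbier coupling turns the butenolide into the α-methylene-γ-lactone; O8 is acylated; the ten-membered ring closes last.
4. Stereochemistry: C10 comes from (R)-citramalic acid; C6 from a lipase resolution of the acrolein-derived enynol; C7 and C8 are set in the Barbier step (attack anti to the vinyl group, chair transition state); C4=C5 is Z by ring constraint; the side-chain alkene is E from a thermodynamic allylic transposition.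

Key step: step 18

Assumption: the lipase is taken to follow the usual empirical rule for secondary alcohols (alkynyl arm as the large group, vinyl as the medium group), so the (R)-enantiomer of 13 is acetylated and the (S)-alcohol is recovered.

**Fragment A: furanone aldehyde**

Step 1
Reactants: 1 (R)-citramalic acid
Product: 2 2-[(4R)-2,2,4-trimethyl-5-oxo-1,3-dioxolan-4-yl]acetic acid
Conditions: Me2C(OMe)2, TsOH·H2O (cat.), acetone, rt
Reagents that add atoms: 2,2-dimethoxypropane, COC(C)(C)OC
Why: Acid-catalysed acetonide (dioxolanone) formation ties the tertiary hydroxyl to its own carboxyl in a five-membered ring and leaves the CH2CO2H arm free; the C10 stereocentre is carried through unchanged.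

Step 2
Reactants: 2 2-[(4R)-2,2,4-trimethyl-5-oxo-1,3-dioxolan-4-yl]acetic acid
Product: 4 (3R)-3-hydroxy-3-methyloxolan-2-one, via hydroxyethyl dioxolanone 3 (not isolated)
Conditions: BH3·SMe2, THF, 0 °C to rt; MeOH quench; then TsOH·H2O (cat.), CH2Cl2, rt
Reagents that add atoms: none
Why: Chemoselective borane reduction of the free carboxylic acid beside the dioxolanone, then acid-catalysed translactonisation with loss of acetone, the standard sequence for malic-type acetonide acids.

Step 3
Reactants: 4 (3R)-3-hydroxy-3-methyloxolan-2-one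
Product: 5 (3R)-3-methyl-3-(trimethylsilyloxy)oxolan-2-one
Conditions: TMSCl, imidazole, DMF, 0 °C to rt
Reagents that add atoms: chlorotrimethylsilane, C[Si](C)(C)Cl
Why: Silylation masks the tertiary hydroxyl so that no alkoxide sits next to the lactone carbonyl in the acetylide addition.

Step 4
Reactants: 5 (3R)-3-methyl-3-(trimethylsilyloxy)oxolan-2-one; 6 2-methylbut-1-en-3-yne
Product: 8 (6R)-6,8-dihydroxy-2,6-dimethyloct-1-en-3-yn-5-one, via silyl ether ynone 7 (not isolated)
Conditions: 6, n-BuLi, THF, −78 °C; add 5, −78 °C; then 1 M HCl, THF, 0 °C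
Reagents that add atoms: none
Why: Acylation of a lithium acetylide by a γ-lactone stops at the ketone stage because the lithium lactolate persists at −78 °C; dilute acid then opens it to the ynone and removes the TMS ether, and C10 is not touched.

Step 5
Reactants: 8 (6R)-6,8-dihydroxy-2,6-dimethyloct-1-en-3-yn-5-one
Product: 9 (2R)-2-(2-hydroxyethyl)-2-methyl-5-(prop-1-en-2-yl)furan-3(2H)-one
Conditions: Et2NH, EtOH, rt
Reagents that add atoms: none
Why: Amine-mediated 5-endo oxa-Michael cyclisation (conjugate addition of Et2NH to the ynone, then addition–elimination by the tertiary hydroxyl) is the classical route from α′-hydroxy ynones to 3(2H)-furanones and should outrun a seven-membered closure by the primary hydroxyl.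

Step 6
Reactants: 9 (2R)-2-(2-hydroxyethyl)-2-methyl-5-(prop-1-en-2-yl)furan-3(2H)-one
Product: 10 2-[(2R)-2-methyl-3-oxo-5-(prop-1-en-2-yl)-2,3-dihydrofuran-2-yl]acetaldehyde
Conditions: Dess–Martin periodinane, CH2Cl2, 0 °C to rt; used at once
Reagents that add atoms: none
Why: Dess–Martin oxidation under non-basic conditions should give the aldehyde without β-elimination of the furanone oxygen from C10.

**Fragment B: bromomethyl butenolide**

Step 7
Reactants: 11 acrolein; 12 tert-butyldimethyl(prop-2-yn-1-yloxy)silane
Product: 13 rac-6-(tert-butyldimethylsilyloxy)hex-1-en-4-yn-3-ol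
Conditions: 12, n-BuLi, THF, −78 °C; then 11, −78 °C; aq. NH4Cl
Reagents that add atoms: none
Why: 1,2-Addition of a lithium acetylide to acrolein at low temperature gives the racemic vinyl alkynyl carbinol.

Step 8
Reactants: 13 rac-6-(tert-butyldimethylsilyloxy)hex-1-en-4-yn-3-ol
Product: 14 (3S)-6-(tert-butyldimethylsilyloxy)hex-1-en-4-yn-3-ol
Conditions: Amano lipase PS, vinyl acetate, hexane, 30 °C, stopped just past half conversion; chromatography
Reagents that add atoms: none
Why: Lipase-catalysed kinetic resolution by transesterification should acetylate the (R)-alcohol and leave the (S)-alcohol, whose carbinol centre becomes C6 of the target.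

Step 9
Reactants: 14 (3S)-6-(tert-butyldimethylsilyloxy)hex-1-en-4-yn-3-ol
Product: 15 (3S,4Z)-6-(tert-butyldimethylsilyloxy)-5-iodohexa-1,4-dien-3-ol
Conditions: Red-Al, THF, 0 °C; EtOAc; then I2, −78 to 0 °C
Reagents that add atoms: iodine, II
Why: Hydroxyl-directed trans-hydroalumination of the propargylic alcohol places aluminium on the distal alkyne carbon, and iodinolysis with retention gives the (Z)-3-iodoallylic alcohol; the vinyl group and the stereocentre are not involved.

Step 10
Reactants: 15 (3S,4Z)-6-(tert-butyldimethylsilyloxy)-5-iodohexa-1,4-dien-3-ol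
Product: 16 (5S)-3-[(tert-butyldimethylsilyloxy)methyl]-5-ethenylfuran-2(5H)-one
Conditions: PdCl2(PPh3)2 (5 mol %), CO (1 atm), K2CO3, THF, rt
Reagents that add atoms: carbon monoxide, [C-]#[O+]
Why: Palladium-catalysed carbonylative lactonisation (oxidative addition to the vinyl iodide, CO insertion, capture of the acyl-palladium by the cis hydroxyl) closes the butenolide without breaking a bond at the stereocentre.

Step 11
Reactants: 16 (5S)-3-[(tert-butyldimethylsilyloxy)methyl]-5-ethenylfuran-2(5H)-one
Product: 17 (5S)-3-(bromomethyl)-5-ethenylfuran-2(5H)-one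
Conditions: Ph3PBr2, CH2Cl2, 0 °C to rt
Reagents that add atoms: dibromotriphenylphosphorane, BrP(Br)(c1ccccc1)(c1ccccc1)c1ccccc1
Why: Dibromotriphenylphosphorane converts a primary silyl ether directly into the bromide (SN2 on the oxyphosphonium) under non-basic conditions that spare the acidic C5–H.

**Fragment C: side-chain acid**

Step 12
Reactants: 18 tert-butyl acrylate; 19 acetaldehyde
Product: 20 tert-butyl 3-hydroxy-2-methylidenebutanoate (racemic)
Conditions: DABCO, 1,4-dioxane/H2O (1:1), rt
Reagents that add atoms: none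
Why: Morita–Baylis–Hillman reaction of an acrylate with acetaldehyde; the racemic carbinol centre is erased in step 14.

Step 13
Reactants: 20 tert-butyl 3-hydroxy-2-methylidenebutanoate
Product: 21 tert-butyl 3-acetoxy-2-methylidenebutanoate (racemic)
Conditions: Ac2O, Et3N, DMAP (cat.), CH2Cl2, 0 °C
Reagents that add atoms: acetic anhydride, CC(=O)OC(C)=O
Why: Standard DMAP-catalysed acetylation of the secondary allylic alcohol.

Step 14
Reactants: 21 tert-butyl 3-acetoxy-2-methylidenebutanoate
Product: 22 tert-butyl (2E)-2-(acetoxymethyl)but-2-enoate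
Conditions: DABCO (20 mol %), THF, reflux
Reagents that add atoms: none
Why: DABCO-catalysed SN2′–SN2′ allylic transposition of a Morita–Baylis–Hillman acetate should deliver the thermodynamically preferred primary acetate with the methyl group trans to the ester (2E).

Step 15
Reactants: 22 tert-butyl (2E)-2-(acetoxymethyl)but-2-enoate
Product: 23 (2E)-2-(acetoxymethyl)but-2-enoic acid
Conditions: TFA, CH2Cl2, 0 °C to rt
Reagents that add atoms: none
Why: Acidolysis (E1) of the tert-butyl ester frees the acid without touching the primary allylic acetate.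

**Coupling and ring closure**

Step 16
Reactants: 10 2-[(2R)-2-methyl-3-oxo-5-(prop-1-en-2-yl)-2,3-dihydrofuran-2-yl]acetaldehyde; 17 (5S)-3-(bromomethyl)-5-ethenylfuran-2(5H)-one
Product: 24 (4S,5S)-5-ethenyl-4-{(1R)-1-hydroxy-2-[(2R)-2-methyl-3-oxo-5-(prop-1-en-2-yl)-2,3-dihydrofuran-2-yl]ethyl}-3-methylideneoxolan-2-one
Conditions: In powder, THF/H2O (4:1), rt
Reagents that add atoms: none
Why: Indium-mediated Barbier allylation, in which the allylindium reacts at its γ-carbon (future C7) on the face anti to the C6 vinyl group and through a Zimmerman–Traxler chair with the aldehyde substituent equatorial; this should fix C7 as S (trans lactone) and C8 as R (anti adduct) and unveil the α-methylene lactone.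

Step 17
Reactants: 24 (4S,5S)-5-ethenyl-4-{(1R)-1-hydroxy-2-[(2R)-2-methyl-3-oxo-5-(prop-1-en-2-yl)-2,3-dihydrofuran-2-yl]ethyl}-3-methylideneoxolan-2-one; 23 (2E)-2-(acetoxymethyl)but-2-enoic acid
Product: 25 (1R)-1-[(2S,3S)-2-ethenyl-4-methylidene-5-oxooxolan-3-yl]-2-[(2R)-2-methyl-3-oxo-5-(prop-1-en-2-yl)-2,3-dihydrofuran-2-yl]ethyl (2E)-2-(acetoxymethyl)but-2-enoate
Conditions: DCC, DMAP, CH2Cl2, 0 °C to rt
Reagents that add atoms: none
Why: Steglich esterification acylates the C8 hydroxyl with retention, and low temperature should keep acylation ahead of translactonisation to O8.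

Step 18
Reactants: 25 (1R)-1-[(2S,3S)-2-ethenyl-4-methylidene-5-oxooxolan-3-yl]-2-[(2R)-2-methyl-3-oxo-5-(prop-1-en-2-yl)-2,3-dihydrofuran-2-yl]ethyl (2E)-2-(acetoxymethyl)but-2-enoate
Product: 26 CNP0176571.1, (6S,7S,8R,10R,4Z)-3,10-epoxy-1-oxogermacra-2,4,11(13)-trien-12,6-olide 8-O-[(2E)-2-(acetoxymethyl)but-2-enoate]
Conditions: Hoveyda–Grubbs second-generation catalyst (20 mol %, in portions), 1,4-benzoquinone (20 mol %), toluene (1 mM), 100 °C, argon sparge
Reagents that add atoms: none
Why: The ruthenium benzylidene is exchanged at the C6 vinyl group, the only monosubstituted alkene, and the resulting C5 alkylidene forms a ruthenacyclobutane with the isopropenyl C=C whose collapse gives the C4=C5 bond and a methylidene that leaves as ethylene. The closest known reaction type is ring-closing metathesis of seco-germacranolide dienes that carry an α-methylene lactone, including closures onto an isopropenyl 3(2H)-furanone that give the furanone-conjugated trisubstituted alkene of a medium ring. The ring formed is the ten-membered carbocycle C1–C10, closed between C4 and C5 as a macrocyclic metathesis in which both alkene CH2 termini are lost; the quaternary C10, the planar furanone and the trans lactone shorten the distance between the two termini. No stereocentre is created, and the alkene should be Z because C3 is held sp2 inside the furanone bridge and the trans lactone spans C6–C7, so the ring cannot reasonably hold the E isomer. Site selectivity is needed and comes from the substrate: the methylene lactone and the trisubstituted side-chain alkene are electron-poor and hindered, and their alternative closures would give a cyclobutene or an eight-membered tetrasubstituted alkene. High dilution, ethylene removal and benzoquinone are there to hold back dimerisation and Ru–H isomerisation of the vinyl and methylene groups.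

**Compound list**

1 | (R)-citramalic acid | C[C@@](O)(CC(=O)O)C(=O)O | starting material
2 | 2-[(4R)-2,2,4-trimethyl-5-oxo-1,3-dioxolan-4-yl]acetic acid | C[C@]1(CC(=O)O)OC(C)(C)OC1=O | intermediate
3 | (5R)-5-(2-hydroxyethyl)-2,2,5-trimethyl-1,3-dioxolan-4-one (not isolated) | C[C@]1(CCO)OC(C)(C)OC1=O | intermediate
4 | (3R)-3-hydroxy-3-methyloxolan-2-one | C[C@@]1(O)CCOC1=O | intermediate
5 | (3R)-3-methyl-3-(trimethylsilyloxy)oxolan-2-one | C[C@@]1(O[Si](C)(C)C)CCOC1=O | intermediate
6 | 2-methylbut-1-en-3-yne | C=C(C)C#C | starting material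
7 | (6R)-8-hydroxy-2,6-dimethyl-6-(trimethylsilyloxy)oct-1-en-3-yn-5-one (not isolated) | C=C(C)C#CC(=O)[C@](C)(O[Si](C)(C)C)CCO | intermediate
8 | (6R)-6,8-dihydroxy-2,6-dimethyloct-1-en-3-yn-5-one | C=C(C)C#CC(=O)[C@](C)(O)CCO | intermediate
9 | (2R)-2-(2-hydroxyethyl)-2-methyl-5-(prop-1-en-2-yl)furan-3(2H)-one | C=C(C)C1=CC(=O)[C@@](C)(CCO)O1 | intermediate
10 | 2-[(2R)-2-methyl-3-oxo-5-(prop-1-en-2-yl)-2,3-dihydrofuran-2-yl]acetaldehyde | C=C(C)C1=CC(=O)[C@@](C)(CC=O)O1 | intermediate
11 | acrolein | C=CC=O | starting material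
12 | tert-butyldimethyl(prop-2-yn-1-yloxy)silane | C#CCO[Si](C)(C)C(C)(C)C | starting material
13 | rac-6-(tert-butyldimethylsilyloxy)hex-1-en-4-yn-3-ol | C=CC(O)C#CCO[Si](C)(C)C(C)(C)C | intermediate
14 | (3S)-6-(tert-butyldimethylsilyloxy)hex-1-en-4-yn-3-ol | C=C[C@H](O)C#CCO[Si](C)(C)C(C)(C)C | intermediate
15 | (3S,4Z)-6-(tert-butyldimethylsilyloxy)-5-iodohexa-1,4-dien-3-ol | C=C[C@H](O)/C=C(\I)CO[Si](C)(C)C(C)(C)C | intermediate
16 | (5S)-3-[(tert-butyldimethylsilyloxy)methyl]-5-ethenylfuran-2(5H)-one | C=C[C@@H]1OC(=O)C(CO[Si](C)(C)C(C)(C)C)=C1 | intermediate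
17 | (5S)-3-(bromomethyl)-5-ethenylfuran-2(5H)-one | C=C[C@@H]1OC(=O)C(CBr)=C1 | intermediate
18 | tert-butyl acrylate | C=CC(=O)OC(C)(C)C | starting material
19 | acetaldehyde | CC=O | starting material
20 | tert-butyl 3-hydroxy-2-methylidenebutanoate (racemic) | C=C(C(C)O)C(=O)OC(C)(C)C | intermediate
21 | tert-butyl 3-acetoxy-2-methylidenebutanoate (racemic) | C=C(C(C)OC(C)=O)C(=O)OC(C)(C)C | intermediate
22 | tert-butyl (2E)-2-(acetoxymethyl)but-2-enoate | C/C=C(\COC(C)=O)C(=O)OC(C)(C)C | intermediate
23 | (2E)-2-(acetoxymethyl)but-2-enoic acid | C/C=C(\COC(C)=O)C(=O)O | intermediate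
24 | (4S,5S)-5-ethenyl-4-{(1R)-1-hydroxy-2-[(2R)-2-methyl-3-oxo-5-(prop-1-en-2-yl)-2,3-dihydrofuran-2-yl]ethyl}-3-methylideneoxolan-2-one | C=C1C(=O)O[C@@H](C=C)[C@@H]1[C@H](O)C[C@@]2(C)OC(C(C)=C)=CC2=O | intermediate
25 | (1R)-1-[(2S,3S)-2-ethenyl-4-methylidene-5-oxooxolan-3-yl]-2-[(2R)-2-methyl-3-oxo-5-(prop-1-en-2-yl)-2,3-dihydrofuran-2-yl]ethyl (2E)-2-(acetoxymethyl)but-2-enoate | C=C1C(=O)O[C@@H](C=C)[C@@H]1[C@H](OC(=O)/C(=C/C)COC(C)=O)C[C@@]2(C)OC(C(C)=C)=CC2=O | intermediate
26 | CNP0176571.1, (6S,7S,8R,10R,4Z)-3,10-epoxy-1-oxogermacra-2,4,11(13)-trien-12,6-olide 8-O-[(2E)-2-(acetoxymethyl)but-2-enoate] | C=C1C(=O)O[C@H]2/C=C(/C)C3=CC(=O)[C@@](C)(C[C@@H](OC(=O)/C(=C/C)COC(C)=O)[C@H]12)O3 | target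

**Count**

Total steps: 18. Longest linear sequence: 9 steps (steps 1–6, then 16–18).

**Steps most likely to fail**

Step 18. The C5 ruthenium alkylidene formed at the C6 vinyl group may rest as a chelate to the neighbouring lactone or ester carbonyl and be consumed by intermolecular dimerisation before it engages the hindered, furanone-conjugated isopropenyl alkene. The fallback is a relay metathesis that sets out from lactone 5. Commercial (2E)-3-methylpent-2-en-4-yn-1-ol is allylated (NaH, allyl bromide) to relay enyne ether F1. Its lithium acetylide is added to 5 in place of that of 6 and gives, through relay silyl ether ynone F2, relay diol ynone F3. Diethylamine then closes relay furanone alcohol F4, Dess–Martin oxidation gives relay aldehyde F5, indium allylation with 17 gives relay alcohol F6, and DCC/DMAP esterification with 23 gives relay ester F7. With the same catalyst, ruthenium should now load at the unhindered allyl ether, expel 2,5-dihydrofuran and arrive as the alkylidene on C4, which closes onto the C6 vinyl group and comes back to the route at target 26.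

Step 16. In the aqueous medium open transition states may compete with the chair, so facial selectivity at the aldehyde carbon can be poor and the C8 epimer may contaminate or dominate 24. The fallback sets out from 10 and 17 under the same allylation and accepts the epimer. The separated 8-epi alcohol F8 is esterified with acid 23 under Mitsunobu conditions (PPh3, DIAD, toluene, 0 °C), which installs the side chain with inversion at C8 and comes back to the route at ester 25.

Step 10. Under the basic carbonylation conditions the doubly activated C5–H of the γ-vinyl butenolide may be removed, eroding configuration through the 2-oxidofuran, and the acyl-palladium may insert the pendant vinyl group. The fallback sets out from iodide 15 and avoids palladium and base at the butenolide stage. Deprotonation (MeLi) and iodine–lithium exchange (t-BuLi, Et2O, −78 °C) followed by CO2 should give, after mild acidification, hydroxy acid F9, which lactonises under acid and comes back to the route at 16.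

**Further compounds**

F1 | step 18 | (2E)-3-methyl-1-(prop-2-en-1-yloxy)pent-2-en-4-yne | C#C/C(C)=C/COCC=C
F2 | step 18 | (2E,8R)-10-hydroxy-3,8-dimethyl-1-(prop-2-en-1-yloxy)-8-(trimethylsilyloxy)dec-2-en-4-yn-7-one (not isolated) | C=CCOC/C=C(\C)C#CC(=O)[C@](C)(O[Si](C)(C)C)CCO
F3 | step 18 | (2E,8R)-8,10-dihydroxy-3,8-dimethyl-1-(prop-2-en-1-yloxy)dec-2-en-4-yn-7-one | C=CCOC/C=C(\C)C#CC(=O)[C@](C)(O)CCO
F4 | step 18 | (2R)-2-(2-hydroxyethyl)-2-methyl-5-[(2E)-4-(prop-2-en-1-yloxy)but-2-en-2-yl]furan-3(2H)-one | C=CCOC/C=C(\C)C1=CC(=O)[C@@](C)(CCO)O1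
F5 | step 18 | 2-{(2R)-2-methyl-3-oxo-5-[(2E)-4-(prop-2-en-1-yloxy)but-2-en-2-yl]-2,3-dihydrofuran-2-yl}acetaldehyde | C=CCOC/C=C(\C)C1=CC(=O)[C@@](C)(CC=O)O1
F6 | step 18 | (4S,5S)-5-ethenyl-4-[(1R)-1-hydroxy-2-{(2R)-2-methyl-3-oxo-5-[(2E)-4-(prop-2-en-1-yloxy)but-2-en-2-yl]-2,3-dihydrofuran-2-yl}ethyl]-3-methylideneoxolan-2-one | C=C1C(=O)O[C@@H](C=C)[C@@H]1[C@H](O)C[C@@]2(C)OC(/C(C)=C/COCC=C)=CC2=O
F7 | step 18 | (1R)-1-[(2S,3S)-2-ethenyl-4-methylidene-5-oxooxolan-3-yl]-2-{(2R)-2-methyl-3-oxo-5-[(2E)-4-(prop-2-en-1-yloxy)but-2-en-2-yl]-2,3-dihydrofuran-2-yl}ethyl (2E)-2-(acetoxymethyl)but-2-enoate | C=C1C(=O)O[C@@H](C=C)[C@@H]1[C@H](OC(=O)/C(=C/C)COC(C)=O)C[C@@]2(C)OC(/C(C)=C/COCC=C)=CC2=O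
F8 | step 16 | (4S,5S)-5-ethenyl-4-{(1S)-1-hydroxy-2-[(2R)-2-methyl-3-oxo-5-(prop-1-en-2-yl)-2,3-dihydrofuran-2-yl]ethyl}-3-methylideneoxolan-2-one | C=C1C(=O)O[C@@H](C=C)[C@@H]1[C@@H](O)C[C@@]2(C)OC(C(C)=C)=CC2=O
F9 | step 10 | (2Z,4S)-2-[(tert-butyldimethylsilyloxy)methyl]-4-hydroxyhexa-2,5-dienoic acid | C=C[C@H](O)/C=C(\C(=O)O)CO[Si](C)(C)C(C)(C)C
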